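**Strategy.** The cyclohexene (ring numbered C1(Me)=C2–C3–C4–C5(H)(Me)–C6(Me)(C1′)) is disconnected at C6–C1 and C5–C4. The cis methyl pair on C5/C6, with chain carbon C1′ on quaternary C6, is the footprint of (E)-2-methylbut-2-enal. One catalytic enantioselective Diels–Alder reaction with (E)-1-(triisopropylsilyloxy)buta-1,3-diene should therefore close the ring, set both stereocentres and leave oxygen at C1 for later conversion into the C1 methyl/C1=C2 olefin. The dienophile is commercial and the diene is one step from crotonaldehyde. The formyl carbon (C1′) is then methylenated and joined by B-alkyl Suzuki coupling to a geranyl-acetate-derived iodoalkene; the sulfonylethylguanidine is attached last.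

Key step: step 2

Remark: ring atoms are numbered as above and chain atoms C1′–C9′ run from the ring to sulfur. The target is taken as the neutral guanidine drawn. A C1 epimer of 4 (exo transition state) would simply be carried along, because C1 becomes a carbonyl carbon in step 6.

**Step 1**
Reactants: 1 crotonaldehyde [(E)-but-2-enal]
Product: 2 (E)-1-(triisopropylsilyloxy)buta-1,3-diene
Conditions: i-Pr3SiOTf, Et3N, Et2O, 0 °C → rt; distillation
Reagents that add atoms: triisopropylsilyl trifluoromethanesulfonate, CC(C)[Si](C(C)C)(C(C)C)OS(=O)(=O)C(F)(F)F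
Why: O-silylation of the enal followed by γ-deprotonation with the amine (silyl dienol ether formation) should give the conjugated diene, the E enol ether being favoured; no stereocentre is formed.

**Step 2**
Reactants: 3 tiglic aldehyde [(E)-2-methylbut-2-enal]; 2 (E)-1-(triisopropylsilyloxy)buta-1,3-diene
Product: 4 (1S,2R,6R)-1,6-dimethyl-2-[(triisopropylsilyl)oxy]cyclohex-3-ene-1-carbaldehyde (methyls cis, formyl cis to the silyloxy group)
Conditions: (S)-1-(2-methylphenyl)-3,3-diphenyltetrahydro-1H,3H-pyrrolo[1,2-c][1,3,2]oxazaborole (20 mol %), HN(SO2CF3)2 (20 mol %), CH2Cl2, −78 → −20 °C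
Reagents that add atoms: none
Why: N-protonation of the oxazaborolidine by triflimide gives a cationic boron Lewis acid that binds the formyl oxygen of 3 (formyl C–H held by the ring oxygen), and the s-trans enal then undergoes a concerted, asynchronous, suprafacial [4+2] cycloaddition with s-cis 2, the unsubstituted diene terminus bonding to the β-carbon (C5–C4) and the oxygenated terminus to the α-carbon (C6–C1). The closest known reaction type is the cationic-oxazaborolidine-catalysed Diels–Alder reaction of α-substituted enals with 1-silyloxy dienes. The six-membered ring is closed by intermolecular cycloaddition, both ring bonds being formed in the same event across one face of each π-system. The cis C5/C6 methyls with formyl trans to the C5 methyl follow from the E geometry of the dienophile, and the absolute configuration from the catalyst: the phenyl group on its convex face lies under the C=C of the bound enal, so the diene should add to the open Re face of the α-carbon, which corresponds to (1S,6R) in 4. The C1 oxygen-bearing centre reflects the endo orientation of the formyl group but is erased in step 6. The step needs ortho regioselectivity (secured by the silyloxy donor, largest HOMO coefficient at the remote terminus), enantiofacial selectivity (secured by two-point binding to the catalyst) and C=C over C=O addition (favoured by the α-substituent).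

**Step 3**
Reactants: 4 Diels–Alder adduct
Product: 5 (1S,2R,6R)-1,6-dimethyl-2-[(triisopropylsilyl)oxy]cyclohexane-1-carbaldehyde
Conditions: H2 (1 atm), 5% Pd/C, EtOAc, rt
Reagents that add atoms: none
Why: Heterogeneous catalytic hydrogenation should saturate the cis-disubstituted C2=C3 olefin well before the hindered neopentyl aldehyde reacts, and the C5/C6 centres cannot epimerise because C6 is quaternary.

**Step 4**
Reactants: 5 saturated aldehyde
Product: 6 {[(1R,2S,3R)-2-ethenyl-2,3-dimethylcyclohexyl]oxy}tri(propan-2-yl)silane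
Conditions: Ph3PCH3Br, KOt-Bu, THF, 0 °C → 50 °C
Reagents that add atoms: methyltriphenylphosphonium bromide, C[P+](c1ccccc1)(c1ccccc1)c1ccccc1.[Br-]
Why: Wittig methylenation with the small unstabilised ylide should convert the non-enolisable neopentyl aldehyde into the C1′=C2′ vinyl group without touching any stereocentre.

**Step 5**
Reactants: 6 vinyl silyl ether
Product: 7 (1R,2S,3R)-2-ethenyl-2,3-dimethylcyclohexan-1-ol
Conditions: Bu4NF, THF, rt → 50 °C
Reagents that add atoms: none
Why: Fluoride-mediated desilylation, driven by the Si–F bond, should free the hindered secondary alcohol; nothing else in 6 responds to fluoride.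

**Step 6**
Reactants: 7 alcohol
Product: 8 (2S,3R)-2-ethenyl-2,3-dimethylcyclohexan-1-one
Conditions: Dess–Martin periodinane, CH2Cl2, rt
Reagents that add atoms: none
Why: Dess–Martin oxidation under neutral conditions should give the ketone at C1; the vinyl group sits on quaternary C6 and cannot move into conjugation.

**Step 7**
Reactants: 8 ketone
Product: 10 (5R,6S)-6-ethenyl-5,6-dimethylcyclohex-1-en-1-yl trifluoromethanesulfonate, via potassium enolate 9 (not isolated)
Conditions: KN(SiMe3)2, THF, −78 °C; then PhN(SO2CF3)2, −78 °C → rt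
Reagents that add atoms: N-phenylbis(trifluoromethanesulfonimide), FC(F)(F)S(=O)(=O)N(c1ccccc1)S(=O)(=O)C(F)(F)F
Why: Enolisation can only occur toward C2 because C6 is quaternary, and O-sulfonylation of that enolate (enol triflate synthesis) fixes the C1=C2 position of the future olefin.

**Step 8**
Reactants: 10 enol triflate
Product: 11 (5R,6S)-6-ethenyl-1,5,6-trimethylcyclohex-1-ene
Conditions: MeMgBr, Fe(acac)3 (5 mol %), THF/NMP, −30 → 0 °C
Reagents that add atoms: methylmagnesium bromide, C[Mg]Br
Why: Iron-catalysed Kumada-type cross-coupling of alkenyl triflates with methyl Grignard reagents is fast at low temperature even for hindered triflates and should install the C1 methyl with the olefin fixed at C1=C2, leaving the vinyl group and both stereocentres untouched.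

**Step 9**
Reactants: 12 geranyl acetate [(2E)-3,7-dimethylocta-2,6-dien-1-yl acetate]
Product: 15 (2E)-3-methyl-6-oxohex-2-en-1-yl acetate, via epoxide 13 (not isolated), via diol 14 (not isolated)
Conditions: mCPBA, CH2Cl2, 0 °C; then H5IO6, THF/H2O, 0 °C → rt
Reagents that add atoms: 3-chloroperbenzoic acid, OOC(=O)c1cccc(Cl)c1
Why: Prilezhaev epoxidation should select the electron-richer 6,7-olefin (the 2,3-olefin is deactivated by the allylic acetate), and periodic acid then hydrolyses the epoxide and cleaves the glycol (Malaprade cleavage) to the aldehyde with the 2E olefin intact.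

**Step 10**
Reactants: 15 aldehyde
Product: 17 (2E)-3-methylhept-2-en-6-yn-1-ol, via acetoxy alkyne 16 (not isolated)
Conditions: dimethyl (1-diazo-2-oxopropyl)phosphonate, K2CO3, MeOH, 0 °C → rt
Reagents that add atoms: dimethyl (1-diazo-2-oxopropyl)phosphonate, COP(=O)(OC)C(=[N+]=[N-])C(C)=O
Why: Seyferth–Gilbert homologation in its Ohira–Bestmann form should convert the aldehyde into the terminal alkyne, and the same carbonate/methanol medium transesterifies the acetate to the free allylic alcohol.

**Step 11**
Reactants: 17 terminal enynol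
Product: 19 (2E)-3-methyloct-2-en-6-yn-1-ol, via dilithio dianion 18 (not isolated)
Conditions: n-BuLi (2.2 equiv), THF, −78 → −20 °C; then MeI (1.1 equiv), −78 °C → rt
Reagents that add atoms: iodomethane, CI
Why: In the alkoxide–acetylide dianion the acetylide carbon is far more nucleophilic toward iodomethane than the lithium alkoxide in THF, so acetylide C-alkylation should give the 2-alkyne selectively.

**Step 12**
Reactants: 19 methyl enynol
Product: 21 (2E,6E)-7-iodo-3-methylocta-2,6-dien-1-ol, via alkenylzirconocene 20 (not isolated)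
Conditions: Cp2ZrHCl (2.5 equiv), THF, rt → 40 °C, dark; then I2, THF, 0 °C
Reagents that add atoms: iodine, II
Why: Syn hydrozirconation of the 2-alkyne, equilibrated by excess hydride so that zirconium rests on the less hindered methyl-bearing carbon, followed by iodinolysis with retention should give the (E)-2-iodoalkene (iodine trans to C5′); the trisubstituted olefin is inert to the reagent.

**Step 13**
Reactants: 11 vinylcyclohexene; 21 iodoalkene
Product: 23 (2E,6E)-3,7-dimethyl-9-[(1S,6R)-1,2,6-trimethylcyclohex-2-en-1-yl]nona-2,6-dien-1-ol, via B-alkyl-9-BBN 22 (not isolated)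
Conditions: 9-BBN-H, THF, 0 °C → rt; then 21, Pd(dppf)Cl2 (5 mol %), AsPh3, Cs2CO3, DMF/THF/H2O, rt
Reagents that add atoms: none
Why: 9-BBN should hydroborate only the monosubstituted vinyl group (anti-Markovnikov, boron on C2′) and the B-alkyl Suzuki–Miyaura coupling forms C2′–C3′ with retention of the iodoalkene geometry, fixing the 6E olefin while tolerating the free hydroxyl.

**Step 14**
Reactants: 23 allylic alcohol
Product: 24 (2E,6E)-1-bromo-3,7-dimethyl-9-[(1S,6R)-1,2,6-trimethylcyclohex-2-en-1-yl]nona-2,6-diene
Conditions: CBr4, PPh3, CH2Cl2, 0 °C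
Reagents that add atoms: tetrabromomethane, BrC(Br)(Br)Br
Why: Appel bromination under neutral conditions should replace the primary allylic hydroxyl by bromide in an SN2 sense, without allylic transposition or loss of the 2E geometry.

**Step 15**
Reactants: 25 hypotaurine (2-aminoethane-1-sulfinic acid)
Product: 26 2-guanidinoethane-1-sulfinic acid (inner salt)
Conditions: 1H-pyrazole-1-carboxamidine hydrochloride, Na2CO3, H2O, rt
Reagents that add atoms: 1H-pyrazole-1-carboxamidine hydrochloride, Cl.NC(=N)n1cccn1
Why: Amidine transfer from the pyrazole carboxamidine to the primary amine (guanidinylation) is a standard reaction of amino acids in aqueous carbonate, and the sulfinate is a spectator.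

**Step 16**
Reactants: 24 allylic bromide; 26 guanidino sulfinic acid
Product: 28 agelasidine C, N-[2-({(2E,6E)-3,7-dimethyl-9-[(1S,6R)-1,2,6-trimethylcyclohex-2-en-1-yl]nona-2,6-dien-1-yl}sulfonyl)ethyl]guanidine, via guanidinium bromide 27 (not isolated)
Conditions: DMF/H2O (9:1), 0 °C → rt; then aq. NaOH (1 equiv), 0 °C
Reagents that add atoms: none
Why: The sulfinate is a soft sulfur nucleophile that should undergo SN2 S-alkylation with the primary allylic bromide to give the sulfone, while the guanidine stays protonated within the inner salt and therefore non-nucleophilic; neutralisation then liberates the free guanidine.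

**Compound list**
1 | crotonaldehyde, (E)-but-2-enal | C/C=C/C=O | starting material
2 | (E)-1-(triisopropylsilyloxy)buta-1,3-diene | C=C/C=C/O[Si](C(C)C)(C(C)C)C(C)C | intermediate
3 | tiglic aldehyde, (E)-2-methylbut-2-enal | C/C=C(/C=O)C | starting material
4 | (1S,2R,6R)-1,6-dimethyl-2-[(triisopropylsilyl)oxy]cyclohex-3-ene-1-carbaldehyde | C[C@@H]1CC=C[C@@H](O[Si](C(C)C)(C(C)C)C(C)C)[C@@]1(C)C=O | intermediate
5 | (1S,2R,6R)-1,6-dimethyl-2-[(triisopropylsilyl)oxy]cyclohexane-1-carbaldehyde | C[C@@H]1CCC[C@@H](O[Si](C(C)C)(C(C)C)C(C)C)[C@@]1(C)C=O | intermediate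
6 | {[(1R,2S,3R)-2-ethenyl-2,3-dimethylcyclohexyl]oxy}tri(propan-2-yl)silane | C[C@@H]1CCC[C@@H](O[Si](C(C)C)(C(C)C)C(C)C)[C@@]1(C)C=C | intermediate
7 | (1R,2S,3R)-2-ethenyl-2,3-dimethylcyclohexan-1-ol | C[C@@H]1CCC[C@@H](O)[C@@]1(C)C=C | intermediate
8 | (2S,3R)-2-ethenyl-2,3-dimethylcyclohexan-1-one | C[C@@H]1CCCC(=O)[C@@]1(C)C=C | intermediate
9 | potassium (5R,6S)-6-ethenyl-5,6-dimethylcyclohex-1-en-1-olate | C[C@@H]1CCC=C([O-])[C@@]1(C)C=C.[K+] | intermediate (not isolated)
10 | (5R,6S)-6-ethenyl-5,6-dimethylcyclohex-1-en-1-yl trifluoromethanesulfonate | C[C@@H]1CCC=C(OS(=O)(=O)C(F)(F)F)[C@@]1(C)C=C | intermediate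
11 | (5R,6S)-6-ethenyl-1,5,6-trimethylcyclohex-1-ene | CC1=CCC[C@@H](C)[C@]1(C)C=C | intermediate
12 | geranyl acetate, (2E)-3,7-dimethylocta-2,6-dien-1-yl acetate | CC(C)=CCC/C(C)=C/COC(C)=O | starting material
13 | (2E)-5-(3,3-dimethyloxiran-2-yl)-3-methylpent-2-en-1-yl acetate (racemic) | CC1(C)OC1CC/C(C)=C/COC(C)=O | intermediate (not isolated)
14 | (2E)-6,7-dihydroxy-3,7-dimethyloct-2-en-1-yl acetate (racemic) | CC(C)(O)C(O)CC/C(C)=C/COC(C)=O | intermediate (not isolated)
15 | (2E)-3-methyl-6-oxohex-2-en-1-yl acetate | O=CCC/C(C)=C/COC(C)=O | intermediate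
16 | (2E)-3-methylhept-2-en-6-yn-1-yl acetate | C#CCC/C(C)=C/COC(C)=O | intermediate (not isolated)
17 | (2E)-3-methylhept-2-en-6-yn-1-ol | C#CCC/C(C)=C/CO | intermediate
18 | dilithium salt of 17 (alkoxide and acetylide) | [Li+].[Li+].[C-]#CCC/C(C)=C/C[O-] | intermediate (not isolated)
19 | (2E)-3-methyloct-2-en-6-yn-1-ol | CC#CCC/C(C)=C/CO | intermediate
20 | (E)-alkenylzirconocene chloride of 19, zirconium on C7 and as O-zirconium alkoxide (cyclopentadienyl ligands drawn σ-bonded) | Cl[Zr](C1C=CC=C1)(C1C=CC=C1)/C(C)=C/CC/C(C)=C/CO[Zr](Cl)(C1C=CC=C1)C1C=CC=C1 | intermediate (not isolated)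
21 | (2E,6E)-7-iodo-3-methylocta-2,6-dien-1-ol | I/C(C)=C/CC/C(C)=C/CO | intermediate
22 | 9-{2-[(1S,6R)-1,2,6-trimethylcyclohex-2-en-1-yl]ethyl}-9-borabicyclo[3.3.1]nonane | CC1=CCC[C@@H](C)[C@]1(C)CCB1C2CCCC1CCC2 | intermediate (not isolated)
23 | (2E,6E)-3,7-dimethyl-9-[(1S,6R)-1,2,6-trimethylcyclohex-2-en-1-yl]nona-2,6-dien-1-ol | CC1=CCC[C@@H](C)[C@]1(C)CC/C(C)=C/CC/C(C)=C/CO | intermediate
24 | (2E,6E)-1-bromo-3,7-dimethyl-9-[(1S,6R)-1,2,6-trimethylcyclohex-2-en-1-yl]nona-2,6-diene | CC1=CCC[C@@H](C)[C@]1(C)CC/C(C)=C/CC/C(C)=C/CBr | intermediate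
25 | hypotaurine, 2-aminoethane-1-sulfinic acid | NCCS(=O)O | starting material
26 | 2-guanidinoethane-1-sulfinic acid (inner salt, drawn neutral) | NC(N)=NCCS(=O)O | intermediate
27 | guanidinium bromide of 28 | CC1=CCC[C@@H](C)[C@]1(C)CC/C(C)=C/CC/C(C)=C/CS(=O)(=O)CCNC(N)=[NH2+].[Br-] | intermediate (not isolated)
28 | agelasidine C, N-[2-({(2E,6E)-3,7-dimethyl-9-[(1S,6R)-1,2,6-trimethylcyclohex-2-en-1-yl]nona-2,6-dien-1-yl}sulfonyl)ethyl]guanidine | CC1=CCC[C@@H](C)[C@]1(C)CC/C(C)=C/CC/C(C)=C/CS(=O)(=O)CCN=C(N)N | target

**Step count.** Total: 16 steps. Longest linear sequence: 11 steps (steps 1–8, 13, 14, 16, from crotonaldehyde). The iodoalkene branch is steps 9–12 and the sulfinate branch is step 15.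

**Steps most likely to fail**

Step 2. The β-substituted enal may react too slowly with the acyclic silyloxy diene at the temperature needed for face control, or carbonyl addition of the silyl dienol ether may compete, so that enantiofacial selectivity or conversion is poor. The fallback sets out from 2 and 3 and comes back at 4. The cycloaddition is run without chiral control (Me2AlCl, CH2Cl2, −78 °C, or thermally in toluene), which should give 4 together with its mirror image, (1R,2S,6S)-1,6-dimethyl-2-[(triisopropylsilyl)oxy]cyclohex-3-ene-1-carbaldehyde F1. The enantiomers are then separated by preparative chromatography on a chiral stationary phase and 4 is carried on as before.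

Step 12. Zirconium may add in part to the internal alkyne carbon, giving a regioisomeric iodide that is hard to remove. The fallback sets out from aldehyde 15 and borane 22 and comes back at alcohol 23, bypassing steps 10–12. Dibromo-olefination of 15 (CBr4, PPh3, CH2Cl2, 0 °C; first stage of the Corey–Fuchs sequence) should give (2E)-7,7-dibromo-3-methylhepta-2,6-dien-1-yl acetate F2. Methanolysis (K2CO3, MeOH) would give (2E)-7,7-dibromo-3-methylhepta-2,6-dien-1-ol F3. Trans-selective mono-coupling of F3 with 22 (PdCl2(DPEphos) or Pd2(dba)3/Xantphos, Cs2CO3, THF/H2O), in which the bromine trans to the chain reacts first, should give (2E,6Z)-7-bromo-3-methyl-9-[(1S,6R)-1,2,6-trimethylcyclohex-2-en-1-yl]nona-2,6-dien-1-ol F4. Stereoretentive Negishi methylation of F4 (Me2Zn, Pd(P(t-Bu)3)2, THF) then places the methyl cis to C5′ and delivers 23.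

Step 16. The zwitterionic sulfinate may dissolve poorly, so that S-alkylation is slow and the allylic bromide is lost to solvolysis or O-alkylation. The fallback sets out from 25 and 24 and comes back at 28. Hypotaurine 25 is N-protected (Boc2O, NaOH, H2O/dioxane) to the DMF-soluble sodium 2-[(tert-butoxycarbonyl)amino]ethane-1-sulfinate F5. Alkylation of 24 with F5 (DMF, rt) should give tert-butyl N-[2-({(2E,6E)-3,7-dimethyl-9-[(1S,6R)-1,2,6-trimethylcyclohex-2-en-1-yl]nona-2,6-dien-1-yl}sulfonyl)ethyl]carbamate F6. Carbamate cleavage under non-protic conditions (Me3SiOTf, 2,6-lutidine, CH2Cl2, 0 °C; then MeOH), chosen to spare the trisubstituted olefins, would give 2-({(2E,6E)-3,7-dimethyl-9-[(1S,6R)-1,2,6-trimethylcyclohex-2-en-1-yl]nona-2,6-dien-1-yl}sulfonyl)ethan-1-amine F7. Guanidinylation of F7 with 1H-pyrazole-1-carboxamidine hydrochloride and i-Pr2NEt in DMF then gives 28.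

**Further compounds**
F1 | step 2 | (1R,2S,6S)-1,6-dimethyl-2-[(triisopropylsilyl)oxy]cyclohex-3-ene-1-carbaldehyde (enantiomer of 4) | C[C@H]1CC=C[C@H](O[Si](C(C)C)(C(C)C)C(C)C)[C@]1(C)C=O
F2 | step 12 | (2E)-7,7-dibromo-3-methylhepta-2,6-dien-1-yl acetate | BrC(Br)=CCC/C(C)=C/COC(C)=O
F3 | step 12 | (2E)-7,7-dibromo-3-methylhepta-2,6-dien-1-ol | BrC(Br)=CCC/C(C)=C/CO
F4 | step 12 | (2E,6Z)-7-bromo-3-methyl-9-[(1S,6R)-1,2,6-trimethylcyclohex-2-en-1-yl]nona-2,6-dien-1-ol | CC1=CCC[C@@H](C)[C@]1(C)CC/C(Br)=C/CC/C(C)=C/CO
F5 | step 16 | sodium 2-[(tert-butoxycarbonyl)amino]ethane-1-sulfinate | [Na+].CC(C)(C)OC(=O)NCCS(=O)[O-]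
F6 | step 16 | tert-butyl N-[2-({(2E,6E)-3,7-dimethyl-9-[(1S,6R)-1,2,6-trimethylcyclohex-2-en-1-yl]nona-2,6-dien-1-yl}sulfonyl)ethyl]carbamate | CC1=CCC[C@@H](C)[C@]1(C)CC/C(C)=C/CC/C(C)=C/CS(=O)(=O)CCNC(=O)OC(C)(C)C
F7 | step 16 | 2-({(2E,6E)-3,7-dimethyl-9-[(1S,6R)-1,2,6-trimethylcyclohex-2-en-1-yl]nona-2,6-dien-1-yl}sulfonyl)ethan-1-amine | CC1=CCC[C@@H](C)[C@]1(C)CC/C(C)=C/CC/C(C)=C/CS(=O)(=O)CCN
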